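**Assumption:** labdane numbering is used throughout. Reading the SMILES gives 5α-H, 9α-H, 10β-Me, equatorial 2α-Cl, 12S and 13R. This is the same absolute series as (+)-sclareolide. Reagent 2 and Cl4NHPI are taken as purchasable.

## Retrosynthetic overview
1. Target 14 comes from photodeconjugation of the 7-en-6-one 13, which comes from anodic allylic C6–H oxidation of the Δ7-ene 11.
2. The succinimide is the last ring formed: NH3 on trans-γ-lactone ester 9, which comes from an alkene shift after C8–O scission of the 8,12-epoxy diester 7.
3. Key disconnection: C13–C14 and C12–H are made together by a visible-light radical hydroalkylation of the exocyclic (E)-β-alkoxyacrylate 5. The bought tricycle sets C12 directly and biases C13, which step 4 then fixes relative to C12.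
4. Compound 5 comes from Claisen condensation and cyclodehydration on 2α-chlorosclareolide 3, which comes from photochemical C2–H chlorination of (+)-sclareolide 1.
5. Ring order: the decalin and O-heterocycle are bought, the tetrahydrofuran is kept as the stereocontrol element, then it is opened and relactonised, and the imide is closed last.

## Route

**Step 1**
Reactants: 1 (+)-sclareolide; 2 N-tert-butyl-N-chloro-3,5-bis(trifluoromethyl)benzamide
Product: 3, 2α-chlorosclareolide (equatorial Cl)
Conditions: 2 (1.1 equiv), Cs2CO3, PhH, white light, 55 °C
Reagents that add atoms: 2, CC(C)(C)N(Cl)C(=O)c1cc(cc(c1)C(F)(F)F)C(F)(F)F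
Why: In this radical-chain aliphatic C–H chlorination (amidyl HAT, then Cl-atom transfer), the bulky electrophilic amidyl radical takes the most accessible electron-rich methylene H (C2, remote from the lactone), and Cl is delivered to the α-face, anti to the axial C4/C10 methyls, giving 2α-Cl.

**Step 2**
Reactants: 3; 4 methyl acetate
Product: 5, methyl (12E)-2α-chloro-8α,12-epoxy-14,15-dinorlabd-12-en-16-oate (exocyclic vinylogous carbonate, ester trans to the ring O)
Conditions: LDA/4 (3 equiv each), THF, −78 °C, then 3, −78 → −30 °C; AcOH; then CSA (10 mol %), 4 Å MS, CH2Cl2, 23 °C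
Reagents that add atoms: methyl acetate, COC(C)=O
Why: A crossed Claisen condensation on the lactone carbonyl is followed by acid-catalysed cyclodehydration of the γ-hydroxy-β-keto ester (hemiketal), in which C8–O is never broken, acid equilibration favours the dipole-minimised E isomer, and no new stereocentre forms.

**Step 3 (key step)**
Reactants: 5; 6 methyl bromoacetate
Product: 7, dimethyl (12S,13R)-2α-chloro-8α,12-epoxylabdane-15,16-dioate (H-12 α; succinate on the β-face, cis to the C17 methyl)
Conditions: 6 (3 equiv, slow addition), fac-Ir(ppy)3 (racemic, 1 mol %), Hantzsch ester (2 equiv), 2,4,6-iPr3C6H2SH (20 mol %), MeCN/CH2Cl2, 450 nm LEDs, 0 °C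
Reagents that add atoms: methyl bromoacetate, COC(=O)CBr
Why: Proposed new method: an anti-Giese photoredox/thiol hydroalkylation of a β-alkoxyacrylate, in which the electrophilic •CH2CO2Me radical (from SET reduction of 6) adds to the nucleophilic α-carbon C13 rather than the β-carbon to give a tertiary α-alkoxy C12 radical; that nucleophilic radical is quenched by polarity-matched HAT from the bulky thiol (thiyl recycled by the Hantzsch ester) faster than it is oxidised or abstracts Br; the axial C17 methyl blocks the β-face, so H-12 arrives from the α-face and gives the contra-steric 12S centre, while α-face attack on the E-alkene gives 13R (weaker bias, and any 13-epimer is corrected in step 4); the closest known reaction types are reductive hydroalkylation of enol ethers and alkenes with α-halo esters, radical α-functionalisation of β-alkoxyacrylates and enaminones, and face-selective H-atom delivery to anomeric radicals.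

**Step 4**
Reactants: 7
Product: 8, methyl (12S,13R)-2α-chloro-labd-8(17)-en-15,12-olid-16-oate (12,13-trans γ-lactone, exocyclic alkene; contains some Δ7 isomer 9)
Conditions: TMSOTf (3 equiv), 2,6-lutidine (4 equiv), CH2Cl2, −20 → 23 °C; aq. citric acid; crude + DBU (0.3 equiv), PhMe, 23 °C
Reagents that add atoms: none (MeOH is lost)
Why: In this silyl-triflate cleavage of a tert-alkyl ether (E1), the O-silylated tertiary C8–O bond ionises and buffered proton loss gives the alkene while C12–O is untouched (12S retained), the freed 12-OH then lactonises on the C15 ester, and DBU equilibrates C13 (α to the ester) to the more stable trans lactone, so 13R is fixed under control of C12.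

**Step 5**
Reactants: 8 (with 9)
Product: 9, the Δ7 isomer (labd-7-ene trans-lactone ester)
Conditions: achiral [N,N′-bis(3,5-di-tert-butylsalicylidene)ethylenediaminato]Co(III)Cl (3 mol %), PhSiH3 (6 mol %), PhH, 23 °C
Reagents that add atoms: none
Why: In this MHAT radical alkene isomerisation, Co–H puts H• on C17 to give the tertiary C8 radical and Co(II) removes the accessible H-7 rather than the hindered tertiary H-9, so the mixture converges on the trisubstituted Δ7 alkene with C9, the chloride, the lactone and the ester untouched.

**Step 6**
Reactants: 9; 10 ammonia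
Product: 11, (12S,13R)-2α-chloro-12-hydroxylabd-7-ene-15,16-dicarboximide
Conditions: NH3 (7 M in MeOH, 5 equiv), 0 → 23 °C, monitored and stopped at the imide
Reagents that add atoms: ammonia, N
Why: Lactone aminolysis is followed by 5-exo-trig N-acylation by the neighbouring methyl ester (succinimide closure), attack in the other order converges on the same product, and no bond at C12 or C13 is broken.

**Step 7**
Reactants: 11; 12 tert-butyl hydroperoxide
Product: 13, (12S,13R)-2α-chloro-12-hydroxy-6-oxolabd-7-ene-15,16-dicarboximide
Conditions: undivided cell, RVC(+)/RVC(−), constant current, Cl4NHPI (20 mol %), pyridine (2 equiv), 12 (2 equiv), LiClO4 (0.1 M), acetone, 23 °C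
Reagents that add atoms: t-BuOOH, CC(C)(C)OO
Why: In this mediated electrochemical allylic C–H oxidation, the anodically formed tetrachloro-PINO radical abstracts the secondary allylic H-6, the allyl radical is trapped by t-BuOO• at its secondary terminus and the peroxide collapses to the enone, while the stronger, inductively deactivated carbinol C12–H, the imide and the chloride survive.

**Step 8**
Reactants: 13
Product: 14, haterumaimide G
Conditions: HMDS, cat. TMSCl, CH2Cl2, 23 °C, evaporate (transient 12-OTMS); hν 350 nm (Pyrex), EtOAc, AcOH (5 mM), c = 5 mM, Ar, 10 °C; MeOH/citric acid, 0 °C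
Reagents that add atoms: none
Why: In this acid-catalysed photochemical deconjugation of a 3-alkylcyclohex-2-enone, the twisted enone triplet is protonated at C7 and the C8 cation loses a C17 proton to give the exocyclic β,γ-enone, which barely absorbs at 350 nm, the absence of base protects C5, C9 and C13, and the transient silyl ether stops 12-OH from capturing C8.

## Compound list
1 | (+)-sclareolide | C[C@@]12CC[C@H]3C(C)(C)CCC[C@]3(C)[C@H]1CC(=O)O2 | starting material
2 | N-tert-butyl-N-chloro-3,5-bis(trifluoromethyl)benzamide | CC(C)(C)N(Cl)C(=O)c1cc(cc(c1)C(F)(F)F)C(F)(F)F | starting material (reagent)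
3 | 2α-chlorosclareolide | C[C@@]12CC[C@H]3C(C)(C)C[C@H](Cl)C[C@]3(C)[C@H]1CC(=O)O2 | intermediate
4 | methyl acetate | COC(C)=O | starting material
5 | methyl (12E)-2α-chloro-8α,12-epoxy-14,15-dinorlabd-12-en-16-oate | C[C@@]12CC[C@H]3C(C)(C)C[C@H](Cl)C[C@]3(C)[C@H]1C/C(=C\C(=O)OC)O2 | intermediate
6 | methyl bromoacetate | COC(=O)CBr | starting material
7 | dimethyl (12S,13R)-2α-chloro-8α,12-epoxylabdane-15,16-dioate | C[C@@]12CC[C@H]3C(C)(C)C[C@H](Cl)C[C@]3(C)[C@H]1C[C@@H]([C@@H](CC(=O)OC)C(=O)OC)O2 | intermediate
8 | methyl (12S,13R)-2α-chlorolabd-8(17)-en-15,12-olid-16-oate (trans lactone) | C=C1CC[C@H]2C(C)(C)C[C@H](Cl)C[C@]2(C)[C@H]1C[C@@H]1OC(=O)C[C@H]1C(=O)OC | intermediate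
9 | methyl (12S,13R)-2α-chlorolabd-7-en-15,12-olid-16-oate | CC1=CC[C@H]2C(C)(C)C[C@H](Cl)C[C@]2(C)[C@H]1C[C@@H]1OC(=O)C[C@H]1C(=O)OC | intermediate
10 | ammonia | N | starting material
11 | (12S,13R)-2α-chloro-12-hydroxylabd-7-ene-15,16-dicarboximide | CC1=CC[C@H]2C(C)(C)C[C@H](Cl)C[C@]2(C)[C@H]1C[C@H](O)[C@H]1CC(=O)NC1=O | intermediate
12 | tert-butyl hydroperoxide | CC(C)(C)OO | starting material
13 | (12S,13R)-2α-chloro-12-hydroxy-6-oxolabd-7-ene-15,16-dicarboximide | CC1=CC(=O)[C@H]2C(C)(C)C[C@H](Cl)C[C@]2(C)[C@H]1C[C@H](O)[C@H]1CC(=O)NC1=O | intermediate
14 | haterumaimide G | C=C1CC(=O)[C@H]2C(C)(C)C[C@H](Cl)C[C@]2(C)[C@H]1C[C@H](O)[C@H]1CC(=O)NC1=O | target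

## Step count
Total steps: 8. Longest linear sequence: 8, from (+)-sclareolide.

## Three steps most likely to fail
1. **Step 3 (proposed new hydroalkylation).**
   - Risks: slow addition of •CH2CO2Me to the ester-bearing C13; thiol consumption by S-alkylation or thiol-ene addition; oxidation of the C12 radical followed by elimination.
   - Fallback (known chemistry, one step longer): reduce 3 to the lactol with DIBAL-H. Then run a decatungstate-photocatalysed hydroacylation of dimethyl maleate, which forms C12–C13. Then reduce the hemiketal with Et3SiH/BF3·OEt2, with hydride arriving from the α-face to give 12S. C13 is set afterwards by the trans-lactone equilibration of step 4.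
2. **Step 4 (ether cleavage).**
   - Risks: sluggish silylation of the hindered ether; formation of Δ8(9), which loses C9; 1,2-shifts of the C8 cation.
   - Fallback: avoid the cation altogether.
     - Open the ring at the lactone stage by Weinreb aminolysis of 3, then dehydrate with SOCl2/pyridine.
     - Apply steps 5 and 7 early to reach the 7-en-6-one Weinreb amide.
     - Add LiCH2CO2Me. The β-keto ester enol then closes onto the enone by oxa-Michael addition to give the 6-oxo analogue of 5.
     - After the step 3 chemistry, open the ether with DBU by retro-oxa-Michael (E1cB), which can only give Δ7.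
3. **Step 8 (photodeconjugation).**
   - Risks: low quantum yield; capture of C8 by oxygen; loss of H-9; secondary 1,3-acyl shift of the product.
   - Fallback: protect 12-OH as the TES ether. Treat with KHMDS (2.2 equiv), where deprotonating the imide N–H first shields C13, to form the extended dienolate. Quench kinetically with AcOH at −78 °C (α-protonation at C7). Remove the TES group with HF·pyridine.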